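## Analysis of the target

Target 19 is a flavonol: a 4H-chromen-4-one (benzo ring A fused to pyranone ring C) with a 4-hydroxyphenyl ring B on C2 and a hydroxyl on C3. It has no stereocentre, so the problem is one of constitution only. Ring A is fully substituted: C4a carries the carbonyl carbon C4, and C5, C6, C7, C8 and C8a carry five neighbouring oxygens (the 5-hydroxyl, three methoxy groups and O1). The free 5-OH (chelated to C4=O), the enolic 3-OH and the electron-rich ring A make the compound sensitive to base, to peroxide under basic conditions and to oxidants that turn polyoxygenated phenols into quinones. The three methyl ethers must survive whatever frees the three hydroxyls. The difficulty lies in the crowded ring A and in telling apart the two oxygens that flank C4a (the C5 oxygen and O1), which sit in equivalent positions relative to the three methoxy groups until one of them is marked. The strategy rests on C4: it is a lone carbonyl carbon between C4a and the C3=C2–aryl unit, so it can enter as carbon monoxide between an aryl iodide at C4a and a terminal arylalkyne that supplies C3, C2 and ring B. The oxygen on C8a then closes ring C, and ring A only has to be made as a pentaoxygenated benzene whose one unsubstituted carbon becomes C4a.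

## Retrosynthetic reasoning

Target 19 from dibenzyl ether 18. The two benzylic C–O bonds at the C5 and C4' oxygens are cut last. The free trihydroxy compound is the most sensitive species of the route, benzyl is distinct from the three methyl ethers, and it is removed under neutral reductive conditions. The forward step must cleave both benzyl ethers without touching C2=C3, C4=O or the methoxy groups.

Flavonol 18 from flavone 15. The C3–O bond is cut. In 15, C3–H is the only C–H of the heterocycle and is acidified by the neighbouring carbonyl, so oxygen can be placed there after the ring is built. This lets the ring-forming step use a plain terminal alkyne. The forward step must turn C3–H into C3–O through the C3 anion and a C3–boron bond without opening the pyranone.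

Flavone 15 from iodophenol 10, alkyne 11 and carbon monoxide 12. Three bonds are cut: C4a–C4, C4–C3 and O1–C2. C4 has no carbon neighbours other than C4a and C3 and is at the carbonyl oxidation level, so it is a one-carbon unit. C3, C2 and ring B form an arylalkyne, and what is left of ring A is an ortho-iodophenol. This cut is convergent, forms ring C in one operation, and fixes the positions of the carbonyl and of O1 by where the iodine and the free hydroxyl sit. Cuts that go through an ortho-hydroxyacetophenone would instead require acylating the crowded ring A. The forward reaction must insert carbon monoxide before the alkyne couples and must close the six-membered ring and not the five-membered one.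

Iodophenol 10 from phenol 9. The C–I bond is cut. Phenol 9 has a single ring hydrogen, ortho to the free hydroxyl and ortho to the benzyloxy group, so electrophilic iodination has only one site.

Phenol 9 from aryl bromide 6. The phenolic C–O bond is traced back to a C–Br bond (halogen–metal exchange, borylation, oxidation). The two oxygens that will flank C4a are introduced one after the other, so the first is already benzylated when the second appears; this is what distinguishes the C5 oxygen from O1.

Aryl bromide 6 from bromophenol 4 and benzyl bromide 5. The O–benzyl bond is cut; a simple phenol alkylation marks the future C5 oxygen.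

Bromophenol 4 from bromoaldehyde 2. The aryl C–O bond is traced back to the aryl–CHO bond (Dakin oxidation). The formyl group of the starting material is a latent hydroxyl.

Bromoaldehyde 2 from 2,3,4-trimethoxybenzaldehyde 1. The C–Br bond is cut. In 1 the formyl group (meta-directing) and the 2- and 4-methoxy groups (para- and ortho-directing) all point to C5. Aldehyde 1 is cheap and already holds the three neighbouring methoxy groups.

## Alternatives that were turned down

Alternative 1: The cut is at the C6–O and C8–O bonds, made on a finished flavonol. In the forward key step the dibromide A1, 3-(benzyloxy)-2-[4-(benzyloxy)phenyl]-6,8-dibromo-5,7-dimethoxy-4H-chromen-4-one, is heated with NaOMe and catalytic CuBr so that both bromides are exchanged for methoxide. The product is the tetramethyl ether A2, 3-(benzyloxy)-2-[4-(benzyloxy)phenyl]-5,6,7,8-tetramethoxy-4H-chromen-4-one.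
- For it: A1 comes from standard chalcone chemistry on a phloroglucinol-derived ketone followed by bromination of the only two free, activated ring A carbons. The C3 oxygen is present from the start, and no pressurised gas is needed. On these points it is stronger than the chosen route, which needs a late C3–H oxidation and an autoclave.
- Against it: two Ullmann-type substitutions must both succeed at bromides that each sit between two ortho oxygens. Protodebromination at either site gives a by-product that differs by one methoxy group only. Hot methoxide also attacks flavones at C2 and opens ring C. A2 then has four methyl ethers, of which exactly the one at C5 must be removed. Chelation-directed Lewis-acid demethylation is possible there, but the C3 oxygen competes for the carbonyl and the C6 methoxy group is the next to be lost.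
- Comparison: the chosen strategy settles all ring A oxygens, and the difference between the C5 oxygen and the methyl ethers, before ring C exists. No C–O bond is formed late on the crowded ring and the final deprotection poses no selectivity problem. The step counts are similar.

Alternative 2: The cut is at the C3–C4 bond. In the forward key step SmI2 reduces the aromatic aldehyde of the dialdehyde A3, 2-(benzyloxy)-6-{1-[4-(benzyloxy)phenyl]-2-oxoethoxy}-3,4,5-trimethoxybenzaldehyde, to a ketyl. The ketyl adds to the tethered aliphatic aldehyde (six-membered exo closure) and gives the flavan-3,4-diol A4, 5-(benzyloxy)-2-[4-(benzyloxy)phenyl]-6,7,8-trimethoxychromane-3,4-diol, as a mixture of stereoisomers.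
- For it: the conditions are mild and neutral, and pinacol cyclisations to six-membered diols are dependable. Both the C3 and C4 oxygens arrive in one step, so no late C3 oxidation is needed; oxidising both carbinols of A4 and letting the product enolise would lead to flavonol 18. On the C3 oxygen it is stronger than the chosen route.
- Against it: A3 is fragile. Its aliphatic aldehyde has an α-hydrogen that is benzylic, α to oxygen and α to the carbonyl, so enolisation, aldol reaction and loss of the phenoxide threaten. An α-aryloxy carbonyl is also the kind of group that divalent samarium cleaves reductively if the wrong carbonyl is reduced first. The hexasubstituted salicylaldehyde behind A3 is no easier to make than iodophenol 10 and needs further O-alkylation and redox steps. Three stereocentres are made only to be erased, and ring C is first reduced and then oxidised twice.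
- Comparison: the chosen route builds ring C directly at its final oxidation level from two stable partners and needs one later oxidation. It is shorter.

Alternative 3: The cut is through ring A, which is built onto a preformed pyranone from a squaric ester. In the forward key step the cyclobutenone A5, 4-{5-(benzyloxy)-6-[4-(benzyloxy)phenyl]-4-oxo-4H-pyran-3-yl}-4-hydroxy-2,3-dimethoxycyclobut-2-en-1-one, is heated. The four-membered ring opens to a dienylketene, the ketene carbon closes onto the pyranone C–H carbon next to O1 (6π closure, forming C8–C8a), and tautomerisation gives the hydroquinone A6, 3-(benzyloxy)-2-[4-(benzyloxy)phenyl]-5,8-dihydroxy-6,7-dimethoxy-4H-chromen-4-one. Selective methylation of the non-chelated 8-OH and hydrogenolysis would finish the synthesis.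
- For it: it is the most convergent plan. All ring A oxygens come from the squarate, the C5 and C8 hydroxyls are distinguished by chelation without protecting-group steps, and the C3 oxygen is present from the start. On convergence and on differentiating the flanking oxygens it is stronger than the chosen route.
- Against it: it needs a 3-oxygenated 2-aryl-4-pyranone metallated at the carbon α to the carbonyl. That pyranone is a multi-step target in itself, and such metallated pyranones tend to ring-open. The 6π closure must engage an electron-poor vinylogous ester double bond and not the usual arene or alkene. The ketene can also be trapped by the tertiary hydroxyl, and A6 is easily oxidised to the corresponding quinone.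
- Comparison: the chosen route uses only simple benzene derivatives and purchased partners. Every step other than the key step is of a standard type, so the risk is concentrated in one operation.

Key step: step 6

Remark on the chemistry: flavone numbering (O1, C2, C3, C4, C4a, C5 to C8, C8a; ring B positions primed) is used for all chromenones. It is assumed that bromination of 1 goes to C5.

## Route

Step 1
Reactants: 1 2,3,4-trimethoxybenzaldehyde
Product: 2 5-bromo-2,3,4-trimethoxybenzaldehyde
Conditions: Br2 (1.05 equiv), NaOAc, AcOH, rt
Reagents that add atoms: bromine, BrBr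
Why: Electrophilic aromatic bromination; C5 is para to the 2-methoxy group, ortho to the 4-methoxy group and meta to the formyl group, so all directing effects agree, whereas C6 lies ortho to the deactivating formyl group. NaOAc buffers the HBr so that no methyl ether is cleaved.

Step 2
Reactants: 2 5-bromo-2,3,4-trimethoxybenzaldehyde
Product: 4 5-bromo-2,3,4-trimethoxyphenol, via aryl formate 3 (not isolated)
Conditions: mCPBA, CH2Cl2, 0 °C to rt; then K2CO3 (cat.), MeOH, rt
Reagents that add atoms: mCPBA (3-chloroperoxybenzoic acid), O=C(OO)c1cccc(Cl)c1
Why: Dakin-type Baeyer–Villiger oxidation; in the peracid adduct of an ortho- and para-alkoxybenzaldehyde the electron-rich aryl group migrates in preference to hydrogen and gives formate 3, which is methanolysed in the same flask. The bromide and the methyl ethers are inert to peracid and to carbonate.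

Step 3
Reactants: 4 5-bromo-2,3,4-trimethoxyphenol; 5 benzyl bromide
Product: 6 1-(benzyloxy)-5-bromo-2,3,4-trimethoxybenzene
Conditions: 5 (1.2 equiv), K2CO3, DMF, rt
Reagents that add atoms: none
Why: Williamson ether synthesis on the phenoxide, the only nucleophilic site; from here on this oxygen is marked as the future C5 oxygen.

Step 4
Reactants: 6 1-(benzyloxy)-5-bromo-2,3,4-trimethoxybenzene
Product: 9 5-(benzyloxy)-2,3,4-trimethoxyphenol, via aryllithium 7 (not isolated), via lithium aryltrimethoxyborate 8 (not isolated)
Conditions: n-BuLi, THF, −78 °C; B(OMe)3, −78 °C to 0 °C; AcOH, 30% aq. H2O2, 0 °C to rt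
Reagents that add atoms: hydrogen peroxide, OO (the new oxygen of 9); n-butyllithium, [Li]CCCC (lithium of 7 and 8 only); trimethyl borate, COB(OC)OC (boron and methoxy groups of 8 only)
Why: Bromine–lithium exchange at −78 °C is faster than any deprotonation, aryllithium 7 is trapped by the borate, and the C–B bond of 8 is oxidised to C–O by aryl migration onto peroxide oxygen (halogen–metal exchange, borylation, oxidation). The acidic peroxide work-up keeps the electron-rich phenol away from basic, air-sensitive conditions; benzyl and methyl ethers are untouched.

Step 5
Reactants: 9 5-(benzyloxy)-2,3,4-trimethoxyphenol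
Product: 10 3-(benzyloxy)-2-iodo-4,5,6-trimethoxyphenol
Conditions: NIS (1.05 equiv), MeCN, 0 °C, dark
Reagents that add atoms: N-iodosuccinimide, O=C1CCC(=O)N1I
Why: Electrophilic aromatic iodination of a phenol; the ring has a single hydrogen, ortho to the free hydroxyl and ortho to the benzyloxy group, so the iodine can enter nowhere else. A mild iodonium source at low temperature limits oxidation of the electron-rich phenol.

Step 6
Reactants: 10 3-(benzyloxy)-2-iodo-4,5,6-trimethoxyphenol; 11 1-(benzyloxy)-4-ethynylbenzene; 12 carbon monoxide
Product: 15 5-(benzyloxy)-2-[4-(benzyloxy)phenyl]-6,7,8-trimethoxy-4H-chromen-4-one, via hydroxyaryl ynone 13 (not isolated), via diethylamino enone 14 (not isolated)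
Conditions: 11 (1.5 equiv), PdCl2(PPh3)2 (5 mol %), CO (20 atm), Et2NH, 120 °C, autoclave
Reagents that add atoms: diethylamine, CCNCC (amino group of 14 only; released again on ring closure)
Why: PdCl2(PPh3)2 is reduced in the flask to zerovalent palladium, which adds oxidatively to the C–I bond of 10; for this electron-rich iodide flanked on both sides this should be the slow step, hence the high temperature. Insertion of CO gives a divalent aroylpalladium species; amine-assisted transfer of the alkynyl group of 11 and reductive elimination form C4a–C4 and C4–C3 and give ynone 13. Diethylamine adds to 13 at the alkyne carbon that carries ring B to give enaminone 14; the ortho hydroxyl then attacks that same carbon in a six-membered endo conjugate addition and diethylamine is expelled, forming O1–C2 and closing ring C. The closest known reaction type is the palladium-catalysed carbonylative Sonogashira coupling of ortho-iodophenols with terminal alkynes in secondary amines, which gives flavones. No stereocentre is formed. Carbonylation before alkynylation is secured by the CO pressure and the absence of copper; six- over five-membered closure is secured by the enaminone, in which the triple bond is gone and only the amine-bearing carbon is electrophilic, so the exo path to an aurone is shut; regiochemistry is secured by the substrate, which has one iodide, one free hydroxyl and a benzyl ether on the other flanking oxygen.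

Step 7
Reactants: 15 5-(benzyloxy)-2-[4-(benzyloxy)phenyl]-6,7,8-trimethoxy-4H-chromen-4-one
Product: 18 5-(benzyloxy)-2-[4-(benzyloxy)phenyl]-3-hydroxy-6,7,8-trimethoxy-4H-chromen-4-one, via 3-lithioflavone 16 (not isolated), via lithium flavon-3-yltrimethoxyborate 17 (not isolated)
Conditions: LiN(iPr)2, THF, −78 °C; B(OMe)3, −78 °C to 0 °C; AcOH, 30% aq. H2O2, 0 °C to rt
Reagents that add atoms: hydrogen peroxide, OO (the C3 oxygen of 18); lithium diisopropylamide, CC(C)[N-]C(C)C.[Li+] (lithium of 16 and 17 only); trimethyl borate, COB(OC)OC (boron and methoxy groups of 17 only)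
Why: C3–H is the most acidic hydrogen of 15 (vinylic and α to the carbonyl); deprotonation by a lithium amide, trapping with the borate and peroxide oxidation is the known lithiation–borylation–oxidation route from flavones to flavonols. At −78 °C the benzylic positions should not be deprotonated and the lithiated pyranone should not ring-open.

Step 8
Reactants: 18 5-(benzyloxy)-2-[4-(benzyloxy)phenyl]-3-hydroxy-6,7,8-trimethoxy-4H-chromen-4-one
Product: 19 3,5-dihydroxy-2-(4-hydroxyphenyl)-6,7,8-trimethoxy-4H-chromen-4-one (3,5,4'-trihydroxy-6,7,8-trimethoxyflavone)
Conditions: H2 (1 atm), Pd/C (10%), EtOAc/MeOH, rt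
Reagents that add atoms: none
Why: Hydrogenolysis of aryl benzyl ethers over palladium on carbon; methyl ethers, the enolic C2=C3 bond and the chelated carbonyl of a flavonol are not reduced at atmospheric pressure. Both benzyl groups fall in one neutral operation, so the sensitive trihydroxy compound is formed last.

## Compound list

1 | 2,3,4-trimethoxybenzaldehyde | COc1ccc(C=O)c(OC)c1OC | starting material
2 | 5-bromo-2,3,4-trimethoxybenzaldehyde | COc1c(Br)cc(C=O)c(OC)c1OC | intermediate
3 | 5-bromo-2,3,4-trimethoxyphenyl formate | COc1c(Br)cc(OC=O)c(OC)c1OC | intermediate
4 | 5-bromo-2,3,4-trimethoxyphenol | COc1c(Br)cc(O)c(OC)c1OC | intermediate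
5 | benzyl bromide | BrCc1ccccc1 | starting material
6 | 1-(benzyloxy)-5-bromo-2,3,4-trimethoxybenzene | COc1c(Br)cc(OCc2ccccc2)c(OC)c1OC | intermediate
7 | [5-(benzyloxy)-2,3,4-trimethoxyphenyl]lithium | [Li]c1cc(OCc2ccccc2)c(OC)c(OC)c1OC | intermediate
8 | lithium [5-(benzyloxy)-2,3,4-trimethoxyphenyl]trimethoxyborate | [Li+].CO[B-](OC)(OC)c1cc(OCc2ccccc2)c(OC)c(OC)c1OC | intermediate
9 | 5-(benzyloxy)-2,3,4-trimethoxyphenol | COc1c(O)cc(OCc2ccccc2)c(OC)c1OC | intermediate
10 | 3-(benzyloxy)-2-iodo-4,5,6-trimethoxyphenol | COc1c(OC)c(OCc2ccccc2)c(I)c(O)c1OC | intermediate
11 | 1-(benzyloxy)-4-ethynylbenzene | C#Cc1ccc(OCc2ccccc2)cc1 | starting material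
12 | carbon monoxide | [C-]#[O+] | starting material
13 | 1-[2-(benzyloxy)-6-hydroxy-3,4,5-trimethoxyphenyl]-3-[4-(benzyloxy)phenyl]prop-2-yn-1-one | COc1c(OC)c(OCc2ccccc2)c(C(=O)C#Cc2ccc(OCc3ccccc3)cc2)c(O)c1OC | intermediate
14 | 1-[2-(benzyloxy)-6-hydroxy-3,4,5-trimethoxyphenyl]-3-[4-(benzyloxy)phenyl]-3-(diethylamino)prop-2-en-1-one (double-bond geometry not defined; either isomer closes) | CCN(CC)C(=CC(=O)c1c(O)c(OC)c(OC)c(OC)c1OCc1ccccc1)c1ccc(OCc2ccccc2)cc1 | intermediate
15 | 5-(benzyloxy)-2-[4-(benzyloxy)phenyl]-6,7,8-trimethoxy-4H-chromen-4-one | COc1c(OC)c(OCc2ccccc2)c2c(=O)cc(-c3ccc(OCc4ccccc4)cc3)oc2c1OC | intermediate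
16 | {5-(benzyloxy)-2-[4-(benzyloxy)phenyl]-6,7,8-trimethoxy-4-oxo-4H-chromen-3-yl}lithium | COc1c(OC)c(OCc2ccccc2)c2c(=O)c([Li])c(-c3ccc(OCc4ccccc4)cc3)oc2c1OC | intermediate
17 | lithium {5-(benzyloxy)-2-[4-(benzyloxy)phenyl]-6,7,8-trimethoxy-4-oxo-4H-chromen-3-yl}trimethoxyborate | [Li+].COc1c(OC)c(OCc2ccccc2)c2c(=O)c([B-](OC)(OC)OC)c(-c3ccc(OCc4ccccc4)cc3)oc2c1OC | intermediate
18 | 5-(benzyloxy)-2-[4-(benzyloxy)phenyl]-3-hydroxy-6,7,8-trimethoxy-4H-chromen-4-one | COc1c(OC)c(OCc2ccccc2)c2c(=O)c(O)c(-c3ccc(OCc4ccccc4)cc3)oc2c1OC | intermediate
19 | 3,5-dihydroxy-2-(4-hydroxyphenyl)-6,7,8-trimethoxy-4H-chromen-4-one (no stereocentre) | COc1c(OC)c(O)c2c(=O)c(O)c(-c3ccc(O)cc3)oc2c1OC | target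

## Step count and least certain steps

Total: 8 steps. Longest linear sequence: 8 steps (1 to 19); compounds 5, 11 and 12 are purchased.

The key step, step 6, is the least certain. Oxidative addition to the electron-rich, doubly ortho-substituted C–I bond is slow, all the more so when the phenol is partly deprotonated by the amine. Catalyst deactivation to palladium black, hydrodeiodination of 10 and oligomerisation of the alkyne may therefore outrun the coupling, and diethylamine may intercept the aroylpalladium species (aminocarbonylation) before the alkyne does. The fallback avoids palladium and CO and sets out from 10 and 11.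
- Phenol 10 is protected (chloromethyl methyl ether, iPr2NEt, CH2Cl2) as 1-(benzyloxy)-2-iodo-4,5,6-trimethoxy-3-(methoxymethoxy)benzene F1.
- Alkyne 11 is formylated (n-BuLi, THF, −78 °C; DMF) to 3-[4-(benzyloxy)phenyl]prop-2-ynal F2.
- Iodine–magnesium exchange on F1 (iPrMgCl·LiCl, THF, −20 °C) and addition to F2 give the propargylic alcohol 1-[2-(benzyloxy)-3,4,5-trimethoxy-6-(methoxymethoxy)phenyl]-3-[4-(benzyloxy)phenyl]prop-2-yn-1-ol F3.
- MnO2 in CH2Cl2 oxidises F3 to the ynone 1-[2-(benzyloxy)-3,4,5-trimethoxy-6-(methoxymethoxy)phenyl]-3-[4-(benzyloxy)phenyl]prop-2-yn-1-one F4.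
- Dilute HCl in MeOH/THF removes the acetal and the route is rejoined at ynone 13, which diethylamine in ethanol should close to 15 through 14 as in the key step.

Step 7 is the next most uncertain. The lithiated pyranone 16 may ring-open by β-elimination of the phenoxide if the temperature rises. Borylation of a hindered vinyl anion between a carbonyl and an aryl group may be incomplete. The amide base may deprotonate a benzylic position, and peroxide may over-oxidise the electron-rich flavonol. The fallback sets out from 15: epoxidation of C2=C3 with dimethyldioxirane (acetone/CH2Cl2, 0 °C) gives the 2,3-epoxide 6-(benzyloxy)-1a-[4-(benzyloxy)phenyl]-3,4,5-trimethoxy-1a,7a-dihydro-7H-oxireno[2,3-b]chromen-7-one F5. Catalytic p-toluenesulfonic acid in CH2Cl2 opens it at C2 and, after loss of the C3 proton, the route is rejoined at 18.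

In step 5 oxidation may compete with substitution: a phenol with a para methoxy group and four further oxygens can be oxidised by the iodonium source towards a quinone with loss of a methyl group. The fallback sets out from 9 and needs no electrophilic halogen on a free phenol. The phenol is converted (chloromethyl methyl ether, iPr2NEt, CH2Cl2) into 1-(benzyloxy)-2,3,4-trimethoxy-5-(methoxymethoxy)benzene F6. Directed ortho-lithiation of the single ring C–H between the acetal oxygen and the benzyloxy group (n-BuLi, TMEDA, THF, −78 °C) and quenching with I2 give 1-(benzyloxy)-2-iodo-4,5,6-trimethoxy-3-(methoxymethoxy)benzene F1, the same compound as in the fallback for step 6. HCl in MeOH removes the acetal and the route is rejoined at 10.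

In step 4 aryllithium 7 may be protonated prematurely or butylated by the 1-bromobutane formed in the exchange, and borylation may be incomplete, all of which return material without the new oxygen. The fallback sets out from 6 and replaces the organolithium sequence by a palladium-catalysed hydroxylation of the aryl bromide (Pd2(dba)3, tBuXPhos, KOH, dioxane/H2O, 100 °C, then acidification). It rejoins the route directly at 9 and makes no new compound (F0).

## Further compounds

F1 | step 6 | 1-(benzyloxy)-2-iodo-4,5,6-trimethoxy-3-(methoxymethoxy)benzene | COCOc1c(I)c(OCc2ccccc2)c(OC)c(OC)c1OC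
F2 | step 6 | 3-[4-(benzyloxy)phenyl]prop-2-ynal | O=CC#Cc1ccc(OCc2ccccc2)cc1
F3 | step 6 | 1-[2-(benzyloxy)-3,4,5-trimethoxy-6-(methoxymethoxy)phenyl]-3-[4-(benzyloxy)phenyl]prop-2-yn-1-ol (racemic) | COCOc1c(C(O)C#Cc2ccc(OCc3ccccc3)cc2)c(OCc2ccccc2)c(OC)c(OC)c1OC
F4 | step 6 | 1-[2-(benzyloxy)-3,4,5-trimethoxy-6-(methoxymethoxy)phenyl]-3-[4-(benzyloxy)phenyl]prop-2-yn-1-one | COCOc1c(C(=O)C#Cc2ccc(OCc3ccccc3)cc2)c(OCc2ccccc2)c(OC)c(OC)c1OC
F5 | step 7 | 6-(benzyloxy)-1a-[4-(benzyloxy)phenyl]-3,4,5-trimethoxy-1a,7a-dihydro-7H-oxireno[2,3-b]chromen-7-one (2,3-epoxide of 15; racemic, ring fusion necessarily cis) | COc1c(OC)c(OCc2ccccc2)c2C(=O)C3OC3(c3ccc(OCc4ccccc4)cc3)Oc2c1OC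
F6 | step 5 | 1-(benzyloxy)-2,3,4-trimethoxy-5-(methoxymethoxy)benzene | COCOc1cc(OCc2ccccc2)c(OC)c(OC)c1OC
F0 | step 4 | none | none
A1 | alternative 1 | 3-(benzyloxy)-2-[4-(benzyloxy)phenyl]-6,8-dibromo-5,7-dimethoxy-4H-chromen-4-one | COc1c(Br)c(OC)c2c(=O)c(OCc3ccccc3)c(-c3ccc(OCc4ccccc4)cc3)oc2c1Br
A2 | alternative 1 | 3-(benzyloxy)-2-[4-(benzyloxy)phenyl]-5,6,7,8-tetramethoxy-4H-chromen-4-one | COc1c(OC)c(OC)c2c(=O)c(OCc3ccccc3)c(-c3ccc(OCc4ccccc4)cc3)oc2c1OC
A3 | alternative 2 | 2-(benzyloxy)-6-{1-[4-(benzyloxy)phenyl]-2-oxoethoxy}-3,4,5-trimethoxybenzaldehyde (racemic) | COc1c(OC)c(OCc2ccccc2)c(C=O)c(OC(C=O)c2ccc(OCc3ccccc3)cc2)c1OC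
A4 | alternative 2 | 5-(benzyloxy)-2-[4-(benzyloxy)phenyl]-6,7,8-trimethoxychromane-3,4-diol (mixture of stereoisomers) | COc1c(OC)c(OCc2ccccc2)c2C(O)C(O)C(c3ccc(OCc4ccccc4)cc3)Oc2c1OC
A5 | alternative 3 | 4-{5-(benzyloxy)-6-[4-(benzyloxy)phenyl]-4-oxo-4H-pyran-3-yl}-4-hydroxy-2,3-dimethoxycyclobut-2-en-1-one (racemic) | COC1=C(OC)C(O)(C1=O)c1coc(-c2ccc(OCc3ccccc3)cc2)c(OCc2ccccc2)c1=O
A6 | alternative 3 | 3-(benzyloxy)-2-[4-(benzyloxy)phenyl]-5,8-dihydroxy-6,7-dimethoxy-4H-chromen-4-one | COc1c(OC)c(O)c2c(=O)c(OCc3ccccc3)c(-c3ccc(OCc4ccccc4)cc3)oc2c1O
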